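**Retrosynthetic overview**
- End game from tetracyclic keto-quinone 18: C10=C20 by quinone-methide tautomerisation/air, CBS reduction of C1=O, then removal of the O-methyl and TBS groups.
- Key step, ring B closed last: Ag(I)/persulfate decarboxylation of a C10-acetic acid gives a C20 radical that adds 7-endo to the only free quinone carbon (C9).
- Ring C: Moore ring expansion of an alkynyl-hydroxycyclobutenone (squaric acid + i-PrMgCl + the C8≡C9 acetylide) gives the 2-methoxy-3-isopropylquinone regiospecifically.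
- Ring A: Diels–Alder reaction of a 2-silyloxydiene (succinic anhydride + vinylMgBr) with a γ-substituted α-methylbutenolide, anti to the side chain (sets C4 and C5).
- C6/C7: catalytic asymmetric vinylogous Mukaiyama aldol of 3-methyl-2-silyloxyfuran with TMS-propynal; ring order lactone → A → C → B.

Assumption: atom numbers (C-1 … C-20) are the icetexane numbers of the target (C-19 = lactone carbonyl, C-18 = C-4 methyl); centres that are destroyed later (C-10 in 13–18, the carbinol carbon in 3 and 15) are carried as mixtures and left undefined in the SMILES.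

Step 1
Reactants: 1 squaric acid
Product: 2 dimethyl squarate
Conditions: HC(OMe)3, MeOH, reflux
Reagents that add atoms: trimethyl orthoformate COC(OC)OC
Why: Orthoester-driven O-methylation of the strongly acidic enediol (vinylogous esterification) is the standard preparation of dialkyl squarates and involves no stereocentre.

Step 2
Reactants: 2 dimethyl squarate
Product: 4 3-methoxy-4-isopropylcyclobut-3-ene-1,2-dione, via carbinol adduct 3 (not isolated)
Conditions: i-PrMgCl, THF, −78 °C; then aq HCl, CH2Cl2, 0 °C → rt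
Reagents that add atoms: isopropylmagnesium chloride CC(C)[Mg]Cl
Why: Grignard 1,2-addition to one squarate carbonyl followed by acid-mediated allylic transposition with loss of methanol (Liebeskind–Moore semisquarate synthesis) gives the 3-alkyl-4-alkoxy dione.

Step 3
Reactants: 5 succinic anhydride
Product: 6 4-oxohex-5-enoic acid
Conditions: CH2=CHMgBr (1.0 equiv), THF, −78 °C; 1 M HCl
Reagents that add atoms: vinylmagnesium bromide C=C[Mg]Br
Why: Mono-addition of a Grignard reagent to a cyclic anhydride (nucleophilic acyl substitution) stops at the keto carboxylate, because the magnesium carboxylate formed on ring opening suppresses over-addition at −78 °C.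

Step 4
Reactants: 6 4-oxohex-5-enoic acid
Product: 7 bis-TIPS silyloxydiene ester
Conditions: TIPSOTf (2.2 equiv), Et3N, Et2O, 0 °C
Reagents that add atoms: triisopropylsilyl trifluoromethanesulfonate CC(C)[Si](C(C)C)(C(C)C)OS(=O)(=O)C(F)(F)F
Why: Soft enolisation/O-silylation of the vinyl ketone gives the 2-silyloxydiene as the (Z)-enol ether (side chain trans to the vinyl group, so the s-cis diene is accessible) and silylates the acid at the same time.

Step 5
Reactants: 8 3-methylfuran-2(5H)-one
Product: 9 2-(tert-butyldimethylsilyloxy)-3-methylfuran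
Conditions: TBSOTf, Et3N, CH2Cl2, 0 °C
Reagents that add atoms: tert-butyldimethylsilyl trifluoromethanesulfonate CC(C)(C)[Si](C)(C)OS(=O)(=O)C(F)(F)F
Why: O-silylation of the butenolide dienolate gives the aromatic 2-silyloxyfuran, the standard nucleophile for vinylogous Mukaiyama aldol reactions.

Step 6
Reactants: 9 2-(tert-butyldimethylsilyloxy)-3-methylfuran; 10 3-(trimethylsilyl)prop-2-ynal
Product: 11 (5R,1'S)-aldol butenolide
Conditions: SiCl4 (1.1 equiv), Denmark (R,R)-bisphosphoramide (5 mol %), i-Pr2NEt (10 mol %), CH2Cl2, −78 °C; aq NaHCO3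
Reagents that add atoms: none
Why: Lewis-base-activated SiCl4 vinylogous Mukaiyama aldol reaction in which the furan γ-carbon attacks the catalyst-bound ynal through an open transition state, which is expected to be anti (erythro) selective, while the chiral phosphoramide–silicon cation fixes the absolute sense, so that C6 (R) and C7 (S) are set together (the catalyst antipode is chosen to give this sense).

Step 7
Reactants: 11 (5R,1'S)-aldol butenolide
Product: 12 TBS-protected aldol butenolide
Conditions: TBSCl, imidazole, DMF, rt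
Reagents that add atoms: tert-butyldimethylsilyl chloride CC(C)(C)[Si](C)(C)Cl
Why: Imidazole-mediated silylation of the secondary propargylic alcohol blocks retro-aldol cleavage and later oxidation at C7 without touching a stereocentre.

Step 8
Reactants: 12 TBS-protected aldol butenolide; 7 bis-TIPS silyloxydiene ester
Product: 14 alkynyl enol-ether acid, via Diels–Alder adduct 13 (not isolated)
Conditions: PhMe (2 M), BHT, 150 °C, sealed tube; then K2CO3, MeOH, 0 °C → rt; 1 M HCl to pH 4
Reagents that add atoms: none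
Why: Thermal Diels–Alder reaction in which the nucleophilic enol-ether terminus (C10) bonds to the butenolide β-carbon (C5) and the vinyl terminus (C3) to C4, the diene approaching the face anti to the C6 side chain so that the obligatory cis ring fusion gives 4S and 5R (C10 forms as an irrelevant epimer mixture), after which K2CO3/MeOH cleaves the silyl ester and the C(sp)–SiMe3 bond while the TIPS enol ether keeps the C1 ketone masked.

Step 9
Reactants: 14 alkynyl enol-ether acid; 4 3-methoxy-4-isopropylcyclobut-3-ene-1,2-dione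
Product: 15 alkynyl hydroxycyclobutenone
Conditions: LDA (2.2 equiv), THF, −78 °C; then 4, −78 °C; AcOH
Reagents that add atoms: none
Why: The lithium acetylide (the acid is carried as its lithium carboxylate) adds 1,2 to the more electrophilic carbonyl of the semisquarate, the one next to C–OMe and not the vinylogous ester carbonyl, which fixes the later quinone substitution pattern; the new carbinol centre is an irrelevant mixture.

Step 10
Reactants: 15 alkynyl hydroxycyclobutenone
Product: 17 quinone keto acid, via quinone silyl enol ether 16 (not isolated)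
Conditions: p-xylene, 138 °C, 1 h; then 1 M HCl, THF, 0 °C
Reagents that add atoms: none
Why: Moore rearrangement (4π electrocyclic opening to the alkynyl vinylketene, ring closure to an aryl/phenoxyl diradical and O→C hydrogen transfer) gives the 2-methoxy-3-isopropylquinone with C8 carrying the side chain and C9–H free, and dilute acid then hydrolyses the silyl enol ether to the C1 ketone.

Step 11
Reactants: 17 quinone keto acid
Product: 18 tetracyclic keto-quinone
Conditions: AgNO3 (0.3 equiv), K2S2O8 (2 equiv), MeCN/H2O 1:1, 0.005 M, 50 °C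
Reagents that add atoms: none
Why: Proposed new method: an intramolecular Jacobsen–Torssell (Minisci-type) alkylation in which Ag(II) oxidises the carboxylate, loss of CO2 gives the nucleophilic primary C20 radical, this radical adds 7-endo to the only unsubstituted and electron-poor quinone carbon (C9) and persulfate re-oxidises the adduct radical to the quinone, the closest known reactions being the intermolecular Ag/persulfate decarboxylative alkylation of alkoxy- and hydroxyquinones and the addition of cyclopropanol-derived β-keto radicals to quinones; no stereocentre is formed and high dilution suppresses intermolecular addition.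

Step 12
Reactants: 18 tetracyclic keto-quinone
Product: 20 enone quinone, via hydroquinone enone 19 (not isolated)
Conditions: Et3N (0.5 equiv), CH2Cl2, O2 (1 atm), rt
Reagents that add atoms: none
Why: Base-mediated tautomerisation of the γ-oxoalkyl quinone through its o-quinone methide (deprotonation at C20, then loss of the C10 proton α to the ketone) gives the conjugated alkenyl hydroquinone, which autoxidises to the quinone, a net dehydrogenation of the type known from alkylquinone to o-quinone methide isomerisations, and the ring fixes the C10=C20 geometry.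

Step 13
Reactants: 20 enone quinone
Product: 22 O-methyl O-TBS ballotiquinone, via hydroquinone alcohol 21 (not isolated)
Conditions: (S)-Me-CBS (0.3 equiv), catecholborane (4 equiv), PhMe, −78 → −40 °C; aq NaHCO3, air, rt
Reagents that add atoms: none
Why: Corey–Bakshi–Shibata reduction with reagent-controlled hydride delivery (alkylidene side as the large group, by analogy with (S)-CBS giving (R)-1-arylethanols) sets C1 as R, while the quinone is reduced in passing to the hydroquinone and returns to the quinone on aerobic work-up.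

Step 14
Reactants: 22 O-methyl O-TBS ballotiquinone
Product: 24 ballotiquinone, via 7-O-TBS ballotiquinone 23 (not isolated)
Conditions: LiOH (3 equiv), THF/H2O, 0 °C; then 48% aq HF, MeCN, 0 °C → rt
Reagents that add atoms: lithium hydroxide [Li+].[OH-]
Why: Addition–elimination hydrolysis of the vinylogous methyl ester (2-methoxyquinone) by hydroxide, then acidification (which re-closes the γ-lactone if it opened) and HF cleavage of the silyl ether unmask the hydroxyquinone and the C7 alcohol without touching a stereocentre.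

**Compound list**
1 | squaric acid (3,4-dihydroxycyclobut-3-ene-1,2-dione) | OC1=C(O)C(=O)C1=O | starting material
2 | dimethyl squarate (3,4-dimethoxycyclobut-3-ene-1,2-dione) | COC1=C(OC)C(=O)C1=O | intermediate
3 | 4-hydroxy-2,3-dimethoxy-4-(propan-2-yl)cyclobut-2-en-1-one (racemic) | COC1=C(OC)C(O)(C(C)C)C1=O | intermediate (not isolated)
4 | 3-methoxy-4-(propan-2-yl)cyclobut-3-ene-1,2-dione | COC1=C(C(C)C)C(=O)C1=O | intermediate
5 | succinic anhydride | O=C1CCC(=O)O1 | starting material
6 | 4-oxohex-5-enoic acid | C=CC(=O)CCC(=O)O | intermediate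
7 | triisopropylsilyl (3Z)-4-[(triisopropylsilyl)oxy]hexa-3,5-dienoate | C=C/C(O[Si](C(C)C)(C(C)C)C(C)C)=C/CC(=O)O[Si](C(C)C)(C(C)C)C(C)C | intermediate
8 | 3-methylfuran-2(5H)-one | CC1=CCOC1=O | starting material
9 | tert-butyl(dimethyl)[(3-methylfuran-2-yl)oxy]silane | Cc1ccoc1O[Si](C)(C)C(C)(C)C | intermediate
10 | 3-(trimethylsilyl)prop-2-ynal | C[Si](C)(C)C#CC=O | starting material
11 | (5R)-5-[(1S)-1-hydroxy-3-(trimethylsilyl)prop-2-yn-1-yl]-3-methylfuran-2(5H)-one | C[Si](C)(C)C#C[C@H](O)[C@@H]1OC(=O)C(C)=C1 | intermediate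
12 | (5R)-5-[(1S)-1-[(tert-butyldimethylsilyl)oxy]-3-(trimethylsilyl)prop-2-yn-1-yl]-3-methylfuran-2(5H)-one | C[Si](C)(C)C#C[C@H](O[Si](C)(C)C(C)(C)C)[C@@H]1OC(=O)C(C)=C1 | intermediate
13 | triisopropylsilyl 2-[(3R,3aR,7aS)-3-[(1S)-1-[(tert-butyldimethylsilyl)oxy]-3-(trimethylsilyl)prop-2-yn-1-yl]-7a-methyl-1-oxo-5-[(triisopropylsilyl)oxy]-1,3,3a,4,7,7a-hexahydro-2-benzofuran-4-yl]acetate (ring position 4 = C-10, epimer mixture) | C[Si](C)(C)C#C[C@H](O[Si](C)(C)C(C)(C)C)[C@@H]1OC(=O)[C@@]2(C)CC=C(O[Si](C(C)C)(C(C)C)C(C)C)C(CC(=O)O[Si](C(C)C)(C(C)C)C(C)C)[C@@H]12 | intermediate (not isolated)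
14 | 2-[(3R,3aR,7aS)-3-[(1S)-1-[(tert-butyldimethylsilyl)oxy]prop-2-yn-1-yl]-7a-methyl-1-oxo-5-[(triisopropylsilyl)oxy]-1,3,3a,4,7,7a-hexahydro-2-benzofuran-4-yl]acetic acid (C-10 epimers) | C#C[C@H](O[Si](C)(C)C(C)(C)C)[C@@H]1OC(=O)[C@@]2(C)CC=C(O[Si](C(C)C)(C(C)C)C(C)C)C(CC(=O)O)[C@@H]12 | intermediate
15 | 2-[(3R,3aR,7aS)-3-[(1S)-1-[(tert-butyldimethylsilyl)oxy]-3-[1-hydroxy-2-methoxy-4-oxo-3-(propan-2-yl)cyclobut-2-en-1-yl]prop-2-yn-1-yl]-7a-methyl-1-oxo-5-[(triisopropylsilyl)oxy]-1,3,3a,4,7,7a-hexahydro-2-benzofuran-4-yl]acetic acid (mixture at the carbinol carbon and C-10) | COC1=C(C(C)C)C(=O)C1(O)C#C[C@H](O[Si](C)(C)C(C)(C)C)[C@@H]2OC(=O)[C@@]3(C)CC=C(O[Si](C(C)C)(C(C)C)C(C)C)C(CC(=O)O)[C@@H]23 | intermediate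
16 | 2-[(3R,3aR,7aS)-3-[(S)-[(tert-butyldimethylsilyl)oxy][4-methoxy-3,6-dioxo-5-(propan-2-yl)cyclohexa-1,4-dien-1-yl]methyl]-7a-methyl-1-oxo-5-[(triisopropylsilyl)oxy]-1,3,3a,4,7,7a-hexahydro-2-benzofuran-4-yl]acetic acid (C-10 epimers) | CC(C)C1=C(OC)C(=O)C=C(C1=O)[C@H](O[Si](C)(C)C(C)(C)C)[C@@H]1OC(=O)[C@@]2(C)CC=C(O[Si](C(C)C)(C(C)C)C(C)C)C(CC(=O)O)[C@@H]12 | intermediate (not isolated)
17 | 2-[(3R,3aR,7aS)-3-[(S)-[(tert-butyldimethylsilyl)oxy][4-methoxy-3,6-dioxo-5-(propan-2-yl)cyclohexa-1,4-dien-1-yl]methyl]-7a-methyl-1,5-dioxooctahydro-2-benzofuran-4-yl]acetic acid (C-10 epimers) | CC(C)C1=C(OC)C(=O)C=C(C1=O)[C@H](O[Si](C)(C)C(C)(C)C)[C@@H]1OC(=O)[C@@]2(C)CCC(=O)C(CC(=O)O)[C@@H]12 | intermediate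
18 | (4S,5R,6R,7S)-7-[(tert-butyldimethylsilyl)oxy]-12-methoxy-1,11,14-trioxoicetexa-8,12-dien-19,6-olide (C-10 epimers) | CC(C)C1=C(OC)C(=O)C2=C(C1=O)[C@H](O[Si](C)(C)C(C)(C)C)[C@@H]1OC(=O)[C@@]3(C)CCC(=O)C(C2)[C@@H]13 | intermediate
19 | (4S,5R,6R,7S)-7-[(tert-butyldimethylsilyl)oxy]-11,14-dihydroxy-12-methoxy-1-oxoicetexa-8,10(20),11,13-tetraen-19,6-olide | CC(C)c1c(OC)c(O)c2c(c1O)[C@H](O[Si](C)(C)C(C)(C)C)[C@@H]1OC(=O)[C@@]3(C)CCC(=O)C(=C2)[C@@H]13 | intermediate (not isolated)
20 | (4S,5R,6R,7S)-7-[(tert-butyldimethylsilyl)oxy]-12-methoxy-1,11,14-trioxoicetexa-8,10(20),12-trien-19,6-olide | CC(C)C1=C(OC)C(=O)C2=C(C1=O)[C@H](O[Si](C)(C)C(C)(C)C)[C@@H]1OC(=O)[C@@]3(C)CCC(=O)C(=C2)[C@@H]13 | intermediate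
21 | (1R,4S,5R,6R,7S)-7-[(tert-butyldimethylsilyl)oxy]-1,11,14-trihydroxy-12-methoxyicetexa-8,10(20),11,13-tetraen-19,6-olide | CC(C)c1c(OC)c(O)c2c(c1O)[C@H](O[Si](C)(C)C(C)(C)C)[C@@H]1OC(=O)[C@@]3(C)CC[C@@H](O)C(=C2)[C@@H]13 | intermediate (not isolated)
22 | (1R,4S,5R,6R,7S)-7-[(tert-butyldimethylsilyl)oxy]-1-hydroxy-12-methoxy-11,14-dioxoicetexa-8,10(20),12-trien-19,6-olide | CC(C)C1=C(OC)C(=O)C2=C(C1=O)[C@H](O[Si](C)(C)C(C)(C)C)[C@@H]1OC(=O)[C@@]3(C)CC[C@@H](O)C(=C2)[C@@H]13 | intermediate
23 | (1R,4S,5R,6R,7S)-7-[(tert-butyldimethylsilyl)oxy]-1,12-dihydroxy-11,14-dioxoicetexa-8,10(20),12-trien-19,6-olide | CC(C)C1=C(O)C(=O)C2=C(C1=O)[C@H](O[Si](C)(C)C(C)(C)C)[C@@H]1OC(=O)[C@@]3(C)CC[C@@H](O)C(=C2)[C@@H]13 | intermediate (not isolated)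
24 | ballotiquinone, (1R,4S,5R,6R,7S)-1,7,12-trihydroxy-11,14-dioxoicetexa-8,10(20),12-trien-19,6-olide | CC(C)C1=C(O)C(=O)C2=C(C1=O)[C@H](O)[C@@H]1OC(=O)[C@@]3(C)CC[C@@H](O)C(=C2)[C@@H]13 | target

**Totals**
Total step count: 14. Longest linear sequence: 10 steps (8 → 24, steps 5–14); the squarate branch (steps 1–2) joins at step 9 and the diene branch (steps 3–4) at step 8.

**Steps most likely to fail**

Step 8 (Diels–Alder). An α-methyl, γ-substituted butenolide is a sluggish dienophile and the diene carries a terminal substituent, so forcing conditions may erode the diene before cycloaddition. The fallback sets out from 12 and uses regiocontrol by an enone instead of by the diene. (E)-4-(Dimethylamino)but-3-en-2-one is silylated (KHMDS, TBSCl) to Rawal's diene F1, which reacts with 12 at 80–100 °C to the amino silyl enol ether cycloadduct F2, again anti to the side chain. Dilute HCl/THF turns this into the C2=C3 enone F3, in which C10 is the only enolisable position. LDA followed by triisopropylsilyl bromoacetate gives the α′-alkylated enone F4. K-Selectride 1,4-reduction with TIPSOTf trapping of the C1–C2 enolate then gives 13, where the fallback comes back to the route (13 is methanolysed to 14 as in step 8).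

Step 11 (radical ring closure). A 7-endo closure by a primary radical has to outrun intermolecular addition, 1,2-acyl shift and over-oxidation. The fallback sets out from 17 and closes the same bond by an ionic reaction. Kochi oxidative decarboxylation (Pb(OAc)4, cat. Cu(OAc)2, pyridine, PhH, 80 °C) gives the α-methylene ketone quinone F5. Na2S2O4 reduces it to the hydroquinone F6. Sc(OTf)3-catalysed intramolecular Friedel–Crafts conjugate addition of the electron-rich ring carbon C9 to the exo-methylene ketone gives the cyclised hydroquinone F7. Oxidation with Ag2O or air returns to 18.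

Step 12 (tautomerisation/autoxidation). The C7–H is also vinylogously acidic, so base may epimerise C7, and o-quinone methides can dimerise. The fallback sets out from 18 and desaturates through the ketone instead. PhSeCl in EtOAc (acid-catalysed selenenylation at the more substituted α-carbon C10) gives the C10 phenylselenide F8. H2O2/pyridine at 0 °C oxidises it to the selenoxide, whose syn-elimination toward the C20 methylene delivers 20, where the fallback comes back to the route.

**Further compounds**
F1 | step 8 | (E)-3-[(tert-butyldimethylsilyl)oxy]-N,N-dimethylbuta-1,3-dien-1-amine (Rawal's diene) | CN(C)/C=C/C(=C)O[Si](C)(C)C(C)(C)C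
F2 | step 8 | amino silyl enol ether cycloadduct (C-3 dimethylamino, C-1 OTBS enol ether, epimer mixture at C-3) | C[Si](C)(C)C#C[C@H](O[Si](C)(C)C(C)(C)C)[C@@H]1OC(=O)[C@@]2(C)C(N(C)C)C=C(O[Si](C)(C)C(C)(C)C)C[C@@H]12
F3 | step 8 | C2=C3 enone (C-1 ketone, C-10 methylene) | C[Si](C)(C)C#C[C@H](O[Si](C)(C)C(C)(C)C)[C@@H]1OC(=O)[C@@]2(C)C=CC(=O)C[C@@H]12
F4 | step 8 | α′-alkylated enone (C-10 CH2CO2TIPS, C-10 epimers) | C[Si](C)(C)C#C[C@H](O[Si](C)(C)C(C)(C)C)[C@@H]1OC(=O)[C@@]2(C)C=CC(=O)C(CC(=O)O[Si](C(C)C)(C(C)C)C(C)C)[C@@H]12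
F5 | step 11 | α-methylene ketone quinone (C10=C20H2) | CC(C)C1=C(OC)C(=O)C=C(C1=O)[C@H](O[Si](C)(C)C(C)(C)C)[C@@H]1OC(=O)[C@@]2(C)CCC(=O)C(=C)[C@@H]12
F6 | step 11 | α-methylene ketone hydroquinone | CC(C)c1c(OC)c(O)cc(c1O)[C@H](O[Si](C)(C)C(C)(C)C)[C@@H]1OC(=O)[C@@]2(C)CCC(=O)C(=C)[C@@H]12
F7 | step 11 | cyclised hydroquinone (hydroquinone of 18, C-10 epimers) | CC(C)c1c(OC)c(O)c2c(c1O)[C@H](O[Si](C)(C)C(C)(C)C)[C@@H]1OC(=O)[C@@]3(C)CCC(=O)C(C2)[C@@H]13
F8 | step 12 | C-10 phenylselenide of 18 (mixture at C-10) | CC(C)C1=C(OC)C(=O)C2=C(C1=O)[C@H](O[Si](C)(C)C(C)(C)C)[C@@H]1OC(=O)[C@@]3(C)CCC(=O)C(C2)([Se]c2ccccc2)[C@@H]13
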